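**Plan**
- Retrosynthetic cuts, in order: the interflavan bond C4(upper)–C8(lower); the C4–C4a bond of the lower pyran ring; the aryl ether bond O1–C8a; the C2–C3 bond of the lower unit.
- Enabling feature: the lower C4 is benzylic to ring A (C4a lies ortho to O1 on the phloroglucinol ring) and also β to the carboxyl carbon, so C4–C4a joins an electron-rich arene carbon to the β-carbon of an alkylidene malonate.
- Forward, lower unit: glycolate aldol (C2–C3), O-arylation with a 3,5-bis(benzyloxy)phenyl unit (O1–C8a), Knoevenagel condensation, Friedel–Crafts Michael closure of the lower pyran ring, loss of one ester carbon.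
- Forward, upper unit: (−)-epicatechin is turned into a C8-brominated C4 electrophile and joined to C8 of the lower unit; saponification and hydrogenolysis finish the synthesis.
- Stereochemistry: lower C2/C3 from the Evans syn-aldol (the O-arylation leaves the C2–O bond intact), lower C4 from 1,3-allylic strain in the ring closure, upper C2/C3 from natural epicatechin, upper C4 by attack anti to the C3 oxygen.

Key step: step 10

Remark: the target is read as epicatechin-(4β→8)-epicatechin with a carboxymethyl group at the lower C4, trans to O3 (lower unit 2R,3R,4S; upper unit 2R,3R,4R); flavan numbering is used for both units.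

**Route**

Step 1
Reactants: 1 (S)-4-benzyloxazolidin-2-one; 2 benzyloxyacetyl chloride
Product: 4 (S)-4-benzyl-3-[2-(benzyloxy)acetyl]oxazolidin-2-one, via lithium oxazolidinide 3 (not isolated)
Conditions: n-BuLi, THF, −78 °C; then 2, −78 → 0 °C
Reagents that add atoms: none
Why: N-acylation of the lithiated oxazolidinone with an acid chloride is the standard way to an Evans glycolate imide and does not touch the stereocentre of the auxiliary.

Step 2
Reactants: 4 (S)-4-benzyl-3-[2-(benzyloxy)acetyl]oxazolidin-2-one; 5 3,4-bis(benzyloxy)benzaldehyde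
Product: 8 (S)-4-benzyl-3-[(2S,3R)-2-(benzyloxy)-3-[3,4-bis(benzyloxy)phenyl]-3-hydroxypropanoyl]oxazolidin-2-one, via dibutylboron Z-enolate 6 (not isolated), via dibutylboron aldolate 7 (not isolated)
Conditions: Bu2BOTf, Et3N, CH2Cl2, −78 → 0 °C; then 5, −78 → 0 °C; pH 7 buffer, MeOH, H2O2, 0 °C
Reagents that add atoms: none
Why: Evans syn-aldol reaction, in which the Z-boron enolate reacts through a Zimmerman–Traxler chair with the aldehyde on the enolate face away from the benzyl group of the auxiliary, which should set the 2S,3R syn pair that becomes C3 and C2 of the lower flavan unit.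

Step 3
Reactants: 8 (S)-4-benzyl-3-[(2S,3R)-2-(benzyloxy)-3-[3,4-bis(benzyloxy)phenyl]-3-hydroxypropanoyl]oxazolidin-2-one
Product: 9 (1R,2R)-2-(benzyloxy)-1-[3,4-bis(benzyloxy)phenyl]propane-1,3-diol
Conditions: LiBH4, MeOH (1 equiv), THF, 0 °C
Reagents that add atoms: none
Why: Reductive cleavage of the N-acyloxazolidinone with LiBH4 should give the primary alcohol and return the auxiliary without epimerising either carbinol centre.

Step 4
Reactants: 9 (1R,2R)-2-(benzyloxy)-1-[3,4-bis(benzyloxy)phenyl]propane-1,3-diol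
Product: 10 (1R,2R)-2-(benzyloxy)-1-[3,4-bis(benzyloxy)phenyl]-3-[(triisopropylsilyl)oxy]propan-1-ol
Conditions: TIPSCl, imidazole, DMF, 0 °C → rt
Reagents that add atoms: chlorotriisopropylsilane, CC(C)[Si](Cl)(C(C)C)C(C)C
Why: Silylation is selective for the primary hydroxyl over the hindered benzylic one, and the bulky triisopropylsilyl group is chosen because it resists carbonate base and 1,3-migration in step 6.

Step 5
Reactants: 11 1,3-bis(benzyloxy)-5-bromobenzene
Product: 12 1,3-bis(benzyloxy)-5-iodobenzene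
Conditions: CuI (5 mol %), trans-N,N'-dimethylcyclohexane-1,2-diamine (10 mol %), NaI, 1,4-dioxane, 110 °C
Reagents that add atoms: sodium iodide, [Na+].[I-]
Why: Aromatic Finkelstein halogen exchange, driven by the low solubility of NaBr in dioxane, should give the aryl iodide needed for the C–O coupling.

Step 6
Reactants: 10 (1R,2R)-2-(benzyloxy)-1-[3,4-bis(benzyloxy)phenyl]-3-[(triisopropylsilyl)oxy]propan-1-ol; 12 1,3-bis(benzyloxy)-5-iodobenzene
Product: 13 {[(2R,3R)-2-(benzyloxy)-3-[3,4-bis(benzyloxy)phenyl]-3-[3,5-bis(benzyloxy)phenoxy]propyl]oxy}triisopropylsilane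
Conditions: 12 (1.5 equiv), CuI (10 mol %), 3,4,7,8-tetramethyl-1,10-phenanthroline (20 mol %), Cs2CO3, toluene, 110 °C, argon
Reagents that add atoms: none
Why: Ullmann-type C–O coupling arylates the caesium alkoxide on oxygen, so the benzylic C–O bond is never broken, C2 keeps its R configuration, and no cation can form at the electron-rich benzylic carbon.

Step 7
Reactants: 13 {[(2R,3R)-2-(benzyloxy)-3-[3,4-bis(benzyloxy)phenyl]-3-[3,5-bis(benzyloxy)phenoxy]propyl]oxy}triisopropylsilane
Product: 14 (2R,3R)-2-(benzyloxy)-3-[3,4-bis(benzyloxy)phenyl]-3-[3,5-bis(benzyloxy)phenoxy]propan-1-ol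
Conditions: TBAF, THF, 0 °C → rt
Reagents that add atoms: none
Why: Fluoride cleaves the silyl ether, and the benzyl and aryl ethers are inert to it.

Step 8
Reactants: 14 (2R,3R)-2-(benzyloxy)-3-[3,4-bis(benzyloxy)phenyl]-3-[3,5-bis(benzyloxy)phenoxy]propan-1-ol
Product: 15 (2S,3R)-2-(benzyloxy)-3-[3,4-bis(benzyloxy)phenyl]-3-[3,5-bis(benzyloxy)phenoxy]propanal
Conditions: Dess–Martin periodinane, NaHCO3, CH2Cl2, 0 °C → rt; used crude
Reagents that add atoms: none
Why: Buffered Dess–Martin oxidation gives the aldehyde without an amine base, which should avoid epimerisation at the α-carbon and β-elimination of the aryloxide.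

Step 9
Reactants: 15 (2S,3R)-2-(benzyloxy)-3-[3,4-bis(benzyloxy)phenyl]-3-[3,5-bis(benzyloxy)phenoxy]propanal; 16 dimethyl malonate
Product: 17 dimethyl 2-[(2R,3R)-2-(benzyloxy)-3-[3,4-bis(benzyloxy)phenyl]-3-[3,5-bis(benzyloxy)phenoxy]propylidene]malonate
Conditions: TiCl4, pyridine, THF, 0 °C → rt
Reagents that add atoms: none
Why: The TiCl4/pyridine variant of the Knoevenagel condensation works at 0 °C with a weak base and is the usual choice for α-alkoxy aldehydes that epimerise or eliminate under amine catalysis; the titanium is base-ligated in THF and should not ionise the aryl ether.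

Step 10
Reactants: 17 dimethyl 2-[(2R,3R)-2-(benzyloxy)-3-[3,4-bis(benzyloxy)phenyl]-3-[3,5-bis(benzyloxy)phenoxy]propylidene]malonate
Product: 18 dimethyl 2-[(2R,3R,4S)-3,5,7-tris(benzyloxy)-2-[3,4-bis(benzyloxy)phenyl]chroman-4-yl]malonate
Conditions: Sc(OTf)3 (10 mol %), 4 Å MS, CH2Cl2, −20 °C → rt
Reagents that add atoms: none
Why: Sc(OTf)3 binds both ester carbonyls of the alkylidene malonate, an ortho carbon of the 3,5-bis(benzyloxy)phenyl ether (the future C4a) adds to the β-carbon (C4), and the arenium ion loses a proton while the malonate enolate is protonated; the closest known reaction type is the Lewis-acid-catalysed intramolecular Friedel–Crafts alkylation of electron-rich aryl ethers by alkylidene malonates, which gives 4-substituted chromans. The pyran ring closes in a 6-exo-trig mode, because the attacked carbon C4 becomes a ring atom and the other alkene carbon stays outside the ring. The new stereocentre C4 (S) is controlled by C3: 1,3-allylic strain with the cis ester keeps the C3–H bond in the plane of the alkene, the O1–C2 tether brings the arene to the face of C4 on the side of C2, and the C4–C4a bond therefore forms anti to the C3 benzyloxy group, in a chair-like arrangement with the C2 aryl group equatorial and the C3 oxygen axial. This 2,3-cis-3,4-trans product should also be the more stable one, since a quasi-axial C4 substituent avoids the C5 benzyloxy group, so any reversibility of the addition works in the same direction. The step needs chemoselectivity for ring A over ring B, which the far higher nucleophilicity of the phloroglucinol triether and the six-membered ring (against an indane from ring B) should secure; the two ortho carbons of the aryl ether are equivalent, so no regiochemical question arises. It must also leave the benzylic C2–O1 bond intact, which a catalytic amount of a chelating Lewis acid at low temperature is meant to ensure.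

Step 11
Reactants: 18 dimethyl 2-[(2R,3R,4S)-3,5,7-tris(benzyloxy)-2-[3,4-bis(benzyloxy)phenyl]chroman-4-yl]malonate
Product: 19 methyl 2-[(2R,3R,4S)-3,5,7-tris(benzyloxy)-2-[3,4-bis(benzyloxy)phenyl]chroman-4-yl]acetate
Conditions: LiCl, H2O, DMSO, 140 °C
Reagents that add atoms: none
Why: Krapcho demethoxycarbonylation, in which chloride cleaves one methyl ester at the methyl group, the carboxylate loses CO2 and water protonates the ester enolate; C4 has no leaving group β to the enolate and should not be affected.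

Step 12
Reactants: 20 (−)-epicatechin
Product: 21 (2R,3R)-5,7-bis(benzyloxy)-2-[3,4-bis(benzyloxy)phenyl]chroman-3-ol (5,7,3',4'-tetra-O-benzylepicatechin)
Conditions: BnBr, K2CO3, DMF, 0 °C → rt, argon
Reagents that add atoms: benzyl bromide, BrCc1ccccc1
Why: Williamson etherification with carbonate as base benzylates the four phenols and leaves the secondary C3 hydroxyl free, and the mild base does not epimerise C2.

Step 13
Reactants: 21 (2R,3R)-5,7-bis(benzyloxy)-2-[3,4-bis(benzyloxy)phenyl]chroman-3-ol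
Product: 22 (2R,3R)-5,7-bis(benzyloxy)-2-[3,4-bis(benzyloxy)phenyl]-8-bromochroman-3-ol
Conditions: NBS, CH2Cl2, −78 °C → rt
Reagents that add atoms: N-bromosuccinimide, O=C1CCC(=O)N1Br
Why: Electrophilic aromatic bromination of the 5,7-dialkoxy ring A goes to C8, the more accessible activated position next to O1, and this bromine blocks the nucleophilic site of the future electrophile.

Step 14
Reactants: 22 (2R,3R)-5,7-bis(benzyloxy)-2-[3,4-bis(benzyloxy)phenyl]-8-bromochroman-3-ol
Product: 23 (2R,3R,4S)-5,7-bis(benzyloxy)-2-[3,4-bis(benzyloxy)phenyl]-8-bromo-4-(2-ethoxyethoxy)chroman-3-ol (4β ether)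
Conditions: DDQ, 2-ethoxyethanol, CH2Cl2, rt
Reagents that add atoms: 2-ethoxyethanol, CCOCCO
Why: DDQ benzylic oxidation abstracts hydride from C4 to give a cation stabilised by the ring A oxygens, which the alcohol captures trans to the C3 hydroxyl; this is the usual way to C4-activated flavan-3-ol building blocks.

Step 15
Reactants: 19 methyl 2-[(2R,3R,4S)-3,5,7-tris(benzyloxy)-2-[3,4-bis(benzyloxy)phenyl]chroman-4-yl]acetate; 23 (2R,3R,4S)-5,7-bis(benzyloxy)-2-[3,4-bis(benzyloxy)phenyl]-8-bromo-4-(2-ethoxyethoxy)chroman-3-ol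
Product: 24 methyl [8-bromo-5,7,3',4'-tetra-O-benzylepicatechin-(4β→8)-3,5,7,3',4'-penta-O-benzylepicatechin-4β-yl]acetate
Conditions: 23 (1.3 equiv), TMSOTf (0.3 equiv), CH2Cl2, −78 → −40 °C
Reagents that add atoms: none
Why: Lewis-acid-promoted flavan C4–C8 coupling as used for procyanidin assembly, in which TMSOTf ionises the C4 ether of 23 and C8 of 19 (the accessible nucleophilic position of its ring A, next to O1) attacks the cation anti to the C3 oxygen and the C2 aryl group to give the 4β (3,4-trans) linkage, while the C8 bromine of 23 prevents self-condensation so that 19 can be the limiting partner.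

Step 16
Reactants: 24 methyl [8-bromo-5,7,3',4'-tetra-O-benzylepicatechin-(4β→8)-3,5,7,3',4'-penta-O-benzylepicatechin-4β-yl]acetate
Product: 25 [8-bromo-5,7,3',4'-tetra-O-benzylepicatechin-(4β→8)-3,5,7,3',4'-penta-O-benzylepicatechin-4β-yl]acetic acid
Conditions: LiOH, THF/MeOH/H2O, rt; then 1 M HCl to pH 3
Reagents that add atoms: lithium hydroxide, [Li+].[OH-]
Why: Saponification of the unhindered methyl ester is compatible with benzyl ethers and the aryl bromide, and no stereocentre is α to the carboxyl group.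

Step 17
Reactants: 25 [8-bromo-5,7,3',4'-tetra-O-benzylepicatechin-(4β→8)-3,5,7,3',4'-penta-O-benzylepicatechin-4β-yl]acetic acid
Product: 26 2-[(2R,3R,4S)-2-(3,4-dihydroxyphenyl)-8-[(2R,3R,4R)-2-(3,4-dihydroxyphenyl)-3,5,7-trihydroxychroman-4-yl]-3,5,7-trihydroxychroman-4-yl]acetic acid (CNP0190976.1)
Conditions: H2 (1 atm), Pd(OH)2/C, NaOAc, THF/MeOH/H2O, rt
Reagents that add atoms: none
Why: Hydrogenolysis over Pd(OH)2/C should cleave the nine benzyl ethers and the aryl C–Br bond in one operation, with NaOAc taking up the HBr so that the acid-labile interflavan bond is not exposed to strong acid.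

**Compound list**

1 | (S)-4-benzyloxazolidin-2-one | O=C1N[C@@H](Cc2ccccc2)CO1 | starting material
2 | benzyloxyacetyl chloride | O=C(Cl)COCc1ccccc1 | starting material
3 | lithium (S)-4-benzyl-2-oxooxazolidin-3-ide | [Li]N1[C@@H](Cc2ccccc2)COC1=O | intermediate (not isolated)
4 | (S)-4-benzyl-3-[2-(benzyloxy)acetyl]oxazolidin-2-one | O=C(COCc1ccccc1)N1[C@@H](Cc2ccccc2)COC1=O | intermediate
5 | 3,4-bis(benzyloxy)benzaldehyde | O=Cc1ccc(OCc2ccccc2)c(OCc2ccccc2)c1 | starting material
6 | dibutylboron Z-enolate of 4 | CCCCB(CCCC)O/C(=C\OCc1ccccc1)N1[C@@H](Cc2ccccc2)COC1=O | intermediate (not isolated)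
7 | dibutylboron aldolate of 8 | O=C([C@@H](OCc1ccccc1)[C@H](OB(CCCC)CCCC)c1ccc(OCc2ccccc2)c(OCc2ccccc2)c1)N1[C@@H](Cc2ccccc2)COC1=O | intermediate (not isolated)
8 | (S)-4-benzyl-3-[(2S,3R)-2-(benzyloxy)-3-[3,4-bis(benzyloxy)phenyl]-3-hydroxypropanoyl]oxazolidin-2-one | O=C([C@@H](OCc1ccccc1)[C@H](O)c1ccc(OCc2ccccc2)c(OCc2ccccc2)c1)N1[C@@H](Cc2ccccc2)COC1=O | intermediate
9 | (1R,2R)-2-(benzyloxy)-1-[3,4-bis(benzyloxy)phenyl]propane-1,3-diol | OC[C@@H](OCc1ccccc1)[C@H](O)c1ccc(OCc2ccccc2)c(OCc2ccccc2)c1 | intermediate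
10 | (1R,2R)-2-(benzyloxy)-1-[3,4-bis(benzyloxy)phenyl]-3-[(triisopropylsilyl)oxy]propan-1-ol | CC(C)[Si](OC[C@@H](OCc1ccccc1)[C@H](O)c1ccc(OCc2ccccc2)c(OCc2ccccc2)c1)(C(C)C)C(C)C | intermediate
11 | 1,3-bis(benzyloxy)-5-bromobenzene | Brc1cc(OCc2ccccc2)cc(OCc2ccccc2)c1 | starting material
12 | 1,3-bis(benzyloxy)-5-iodobenzene | Ic1cc(OCc2ccccc2)cc(OCc2ccccc2)c1 | intermediate
13 | {[(2R,3R)-2-(benzyloxy)-3-[3,4-bis(benzyloxy)phenyl]-3-[3,5-bis(benzyloxy)phenoxy]propyl]oxy}triisopropylsilane | CC(C)[Si](OC[C@@H](OCc1ccccc1)[C@H](Oc1cc(OCc2ccccc2)cc(OCc2ccccc2)c1)c1ccc(OCc2ccccc2)c(OCc2ccccc2)c1)(C(C)C)C(C)C | intermediate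
14 | (2R,3R)-2-(benzyloxy)-3-[3,4-bis(benzyloxy)phenyl]-3-[3,5-bis(benzyloxy)phenoxy]propan-1-ol | OC[C@@H](OCc1ccccc1)[C@H](Oc1cc(OCc2ccccc2)cc(OCc2ccccc2)c1)c1ccc(OCc2ccccc2)c(OCc2ccccc2)c1 | intermediate
15 | (2S,3R)-2-(benzyloxy)-3-[3,4-bis(benzyloxy)phenyl]-3-[3,5-bis(benzyloxy)phenoxy]propanal | O=C[C@@H](OCc1ccccc1)[C@H](Oc1cc(OCc2ccccc2)cc(OCc2ccccc2)c1)c1ccc(OCc2ccccc2)c(OCc2ccccc2)c1 | intermediate
16 | dimethyl malonate | COC(=O)CC(=O)OC | starting material
17 | dimethyl 2-[(2R,3R)-2-(benzyloxy)-3-[3,4-bis(benzyloxy)phenyl]-3-[3,5-bis(benzyloxy)phenoxy]propylidene]malonate | COC(=O)C(C(=O)OC)=C[C@@H](OCc1ccccc1)[C@@H](c1ccc(OCc2ccccc2)c(OCc2ccccc2)c1)Oc1cc(OCc2ccccc2)cc(OCc2ccccc2)c1 | intermediate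
18 | dimethyl 2-[(2R,3R,4S)-3,5,7-tris(benzyloxy)-2-[3,4-bis(benzyloxy)phenyl]chroman-4-yl]malonate | COC(=O)C(C(=O)OC)[C@H]1c2c(OCc3ccccc3)cc(OCc3ccccc3)cc2O[C@H](c2ccc(OCc3ccccc3)c(OCc3ccccc3)c2)[C@@H]1OCc1ccccc1 | intermediate
19 | methyl 2-[(2R,3R,4S)-3,5,7-tris(benzyloxy)-2-[3,4-bis(benzyloxy)phenyl]chroman-4-yl]acetate | COC(=O)C[C@H]1c2c(OCc3ccccc3)cc(OCc3ccccc3)cc2O[C@H](c2ccc(OCc3ccccc3)c(OCc3ccccc3)c2)[C@@H]1OCc1ccccc1 | intermediate
20 | (−)-epicatechin | C1c2c(O)cc(O)cc2O[C@H](c2ccc(O)c(O)c2)[C@@H]1O | starting material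
21 | (2R,3R)-5,7-bis(benzyloxy)-2-[3,4-bis(benzyloxy)phenyl]chroman-3-ol | C1c2c(OCc3ccccc3)cc(OCc3ccccc3)cc2O[C@H](c2ccc(OCc3ccccc3)c(OCc3ccccc3)c2)[C@@H]1O | intermediate
22 | (2R,3R)-5,7-bis(benzyloxy)-2-[3,4-bis(benzyloxy)phenyl]-8-bromochroman-3-ol | C1c2c(OCc3ccccc3)cc(OCc3ccccc3)c(Br)c2O[C@H](c2ccc(OCc3ccccc3)c(OCc3ccccc3)c2)[C@@H]1O | intermediate
23 | (2R,3R,4S)-5,7-bis(benzyloxy)-2-[3,4-bis(benzyloxy)phenyl]-8-bromo-4-(2-ethoxyethoxy)chroman-3-ol | CCOCCO[C@H]1c2c(OCc3ccccc3)cc(OCc3ccccc3)c(Br)c2O[C@H](c2ccc(OCc3ccccc3)c(OCc3ccccc3)c2)[C@@H]1O | intermediate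
24 | methyl [8-bromo-5,7,3',4'-tetra-O-benzylepicatechin-(4β→8)-3,5,7,3',4'-penta-O-benzylepicatechin-4β-yl]acetate | COC(=O)C[C@H]1c2c(OCc3ccccc3)cc(OCc3ccccc3)c([C@H]3c4c(OCc5ccccc5)cc(OCc5ccccc5)c(Br)c4O[C@H](c4ccc(OCc5ccccc5)c(OCc5ccccc5)c4)[C@@H]3O)c2O[C@H](c2ccc(OCc3ccccc3)c(OCc3ccccc3)c2)[C@@H]1OCc1ccccc1 | intermediate
25 | [8-bromo-5,7,3',4'-tetra-O-benzylepicatechin-(4β→8)-3,5,7,3',4'-penta-O-benzylepicatechin-4β-yl]acetic acid | OC(=O)C[C@H]1c2c(OCc3ccccc3)cc(OCc3ccccc3)c([C@H]3c4c(OCc5ccccc5)cc(OCc5ccccc5)c(Br)c4O[C@H](c4ccc(OCc5ccccc5)c(OCc5ccccc5)c4)[C@@H]3O)c2O[C@H](c2ccc(OCc3ccccc3)c(OCc3ccccc3)c2)[C@@H]1OCc1ccccc1 | intermediate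
26 | 2-[(2R,3R,4S)-2-(3,4-dihydroxyphenyl)-8-[(2R,3R,4R)-2-(3,4-dihydroxyphenyl)-3,5,7-trihydroxychroman-4-yl]-3,5,7-trihydroxychroman-4-yl]acetic acid | O=C(O)C[C@H]1c2c(O)cc(O)c([C@H]3c4c(O)cc(O)cc4O[C@H](c4ccc(O)c(O)c4)[C@@H]3O)c2O[C@H](c2ccc(O)c(O)c2)[C@@H]1O | target

**Totals**

Total step count: 17. Longest linear sequence: 13 steps (steps 1–4, 6–11 and 15–17).

**Steps most likely to fail**

Step 10. The ring closure may show poor facial selectivity at C4, or the Lewis acid may ionise the benzylic C2–O1 bond before the arene adds. The fallback sets out from 21 and comes back at 19, and it reaches the lower unit by substitution at C4 of the natural flavan in place of the ring closure. Compound 21 would be benzylated at O3 (NaH, BnBr, DMF) to 3,5,7,3',4'-penta-O-benzylepicatechin F1. Oxidation with DDQ in the presence of 2-ethoxyethanol would give 4β-(2-ethoxyethoxy)-3,5,7,3',4'-penta-O-benzylepicatechin F2. Treatment of this ether with TMSOTf and 1-(tert-butyldimethylsilyloxy)-1-methoxyethene in CH2Cl2 at −78 °C should let the ketene silyl acetal attack the C4 cation anti to the C3 benzyloxy group and give 19.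

Step 6. The hindered secondary alkoxide may couple slowly, the silyl group may migrate to the benzylic oxygen at 110 °C, or the benzylic alcohol may be oxidised at the copper centre. The fallback sets out from 10 and comes back at 13, and it forms the benzylic C–O bond with inversion in place of the O–aryl bond. Dess–Martin oxidation of 10 would give (R)-2-(benzyloxy)-1-[3,4-bis(benzyloxy)phenyl]-3-[(triisopropylsilyl)oxy]propan-1-one F3. Chelation-controlled reduction with Zn(BH4)2 in Et2O at −20 °C should give the anti alcohol (1S,2R)-2-(benzyloxy)-1-[3,4-bis(benzyloxy)phenyl]-3-[(triisopropylsilyl)oxy]propan-1-ol F4. A Mitsunobu reaction of this alcohol with commercial 3,5-bis(benzyloxy)phenol (PPh3, DIAD, toluene, 0 °C) should then give 13 with inversion at the benzylic carbon.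

Step 9. The aldehyde may lose the aryloxide by β-elimination, epimerise at its α-carbon, or be attacked by ring A at the TiCl4-activated carbonyl group before the malonate condenses. The fallback sets out from 15 and comes back at 19, and it uses a more acidic and more electrophilic malonate equivalent under nearly neutral conditions. Condensation of 15 with Meldrum's acid and catalytic ethylenediammonium diacetate in CH2Cl2 at rt would give 5-[(2R,3R)-2-(benzyloxy)-3-[3,4-bis(benzyloxy)phenyl]-3-[3,5-bis(benzyloxy)phenoxy]propylidene]-2,2-dimethyl-1,3-dioxane-4,6-dione F5. This much stronger acceptor should be trapped by ring A in the same flask (if needed after adding catalytic Sc(OTf)3) to give 5-[(2R,3R,4S)-3,5,7-tris(benzyloxy)-2-[3,4-bis(benzyloxy)phenyl]chroman-4-yl]-2,2-dimethyl-1,3-dioxane-4,6-dione F6. Heating this adduct in MeOH/pyridine should open the dioxanedione, expel acetone and CO2, and give 19.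

**Further compounds**

F1 | step 10 | 3,5,7,3',4'-penta-O-benzylepicatechin | C1c2c(OCc3ccccc3)cc(OCc3ccccc3)cc2O[C@H](c2ccc(OCc3ccccc3)c(OCc3ccccc3)c2)[C@@H]1OCc1ccccc1
F2 | step 10 | 4β-(2-ethoxyethoxy)-3,5,7,3',4'-penta-O-benzylepicatechin | CCOCCO[C@H]1c2c(OCc3ccccc3)cc(OCc3ccccc3)cc2O[C@H](c2ccc(OCc3ccccc3)c(OCc3ccccc3)c2)[C@@H]1OCc1ccccc1
F3 | step 6 | (R)-2-(benzyloxy)-1-[3,4-bis(benzyloxy)phenyl]-3-[(triisopropylsilyl)oxy]propan-1-one | CC(C)[Si](OC[C@@H](OCc1ccccc1)C(=O)c1ccc(OCc2ccccc2)c(OCc2ccccc2)c1)(C(C)C)C(C)C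
F4 | step 6 | (1S,2R)-2-(benzyloxy)-1-[3,4-bis(benzyloxy)phenyl]-3-[(triisopropylsilyl)oxy]propan-1-ol | CC(C)[Si](OC[C@@H](OCc1ccccc1)[C@@H](O)c1ccc(OCc2ccccc2)c(OCc2ccccc2)c1)(C(C)C)C(C)C
F5 | step 9 | 5-[(2R,3R)-2-(benzyloxy)-3-[3,4-bis(benzyloxy)phenyl]-3-[3,5-bis(benzyloxy)phenoxy]propylidene]-2,2-dimethyl-1,3-dioxane-4,6-dione | CC1(C)OC(=O)C(=C[C@@H](OCc2ccccc2)[C@@H](c2ccc(OCc3ccccc3)c(OCc3ccccc3)c2)Oc2cc(OCc3ccccc3)cc(OCc3ccccc3)c2)C(=O)O1
F6 | step 9 | 5-[(2R,3R,4S)-3,5,7-tris(benzyloxy)-2-[3,4-bis(benzyloxy)phenyl]chroman-4-yl]-2,2-dimethyl-1,3-dioxane-4,6-dione | CC1(C)OC(=O)C([C@H]2c3c(OCc4ccccc4)cc(OCc4ccccc4)cc3O[C@H](c3ccc(OCc4ccccc4)c(OCc4ccccc4)c3)[C@@H]2OCc2ccccc2)C(=O)O1
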